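**Retrosynthetic overview**

1. Ring A is bought ready-made as acetophenone 1. Its missing oxygen (the future 8-O) is installed para to a phenol and the ring is dressed before coupling: 1 → 2 → 4 → 5 → 6.
2. Ring B is bought ready-made as aldehyde 7. The key disconnection is the Cα–Cβ bond of chalcone 9, made by an intermolecular Claisen–Schmidt aldol condensation of 6 with 7.
3. Ring C (the pyranone) is the only ring that is built, and it is closed after the aldol by oxidative cyclisation of 9 to flavonol 11.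
4. End game: 11 → 12 (3-O-benzyl) → 13 (5,8-diol) → 14 (8-acetate; the chelated 5-OH stays free) → 15 by hydrogenolysis of the benzyl ethers.

Assumption: the target has no stereocentre, so no enantiocontrol is needed; the chiral compounds that occur only in the flask or in a fallback are racemic.

**Route**

Step 1
Reactants: 1 1-(2,6-dihydroxy-4-methoxyphenyl)ethanone (2',6'-dihydroxy-4'-methoxyacetophenone, commercial)
Product: 2 1-[2-(benzyloxy)-6-hydroxy-4-methoxyphenyl]ethanone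
Conditions: BnBr (1.05 equiv), K2CO3 (1.1 equiv), acetone, reflux, 6 h
Reagents that add atoms: benzyl bromide, BrCc1ccccc1
Why: Williamson ether synthesis; the two OH groups of 1 are equivalent by symmetry, and after the first alkylation the remaining OH is chelated to the ketone, so the reaction stops cleanly at the mono-ether.

Step 2
Reactants: 2 1-[2-(benzyloxy)-6-hydroxy-4-methoxyphenyl]ethanone
Product: 4 1-[2-(benzyloxy)-3,6-dihydroxy-4-methoxyphenyl]ethanone, via aryl potassium sulfate 3 (not isolated)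
Conditions: K2S2O8 (1.1 equiv), 10% aq NaOH/pyridine, 5–20 °C, 24 h, Ar; recover unreacted 2 at pH 5; then 2 M HCl, Na2SO3, 70 °C, 30 min
Reagents that add atoms: potassium peroxodisulfate, [K+].[K+].[O-]S(=O)(=O)OOS(=O)(=O)[O-]
Why: Elbs persulfate oxidation; the phenoxide of 2 attacks the peroxide oxygen at the free position para to its only OH (C-3), and acid hydrolysis of sulfate 3 frees the hydroquinone, as in the classical oxidation of 2-hydroxy-4,6-dimethoxyacetophenone.

Step 3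
Reactants: 4 1-[2-(benzyloxy)-3,6-dihydroxy-4-methoxyphenyl]ethanone
Product: 5 1-[2-(benzyloxy)-4-methoxy-3,6-bis(methoxymethoxy)phenyl]ethanone
Conditions: NaH (2.3 equiv), MOMCl (2.5 equiv), degassed DMF, 0 °C → rt, Ar
Reagents that add atoms: chloromethyl methyl ether, COCCl
Why: Williamson-type acetal protection; both phenols (including the chelated 6-OH) are alkylated as their sodium phenoxides, so no regioselection is needed and the future ring oxygen stays marked by the benzyl group.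

Step 4
Reactants: 5 1-[2-(benzyloxy)-4-methoxy-3,6-bis(methoxymethoxy)phenyl]ethanone
Product: 6 1-[2-hydroxy-4-methoxy-3,6-bis(methoxymethoxy)phenyl]ethanone
Conditions: H2 (1 atm), 10% Pd/C, EtOAc, rt
Reagents that add atoms: none
Why: Catalytic hydrogenolysis cleaves only the benzyl ether under neutral conditions (MOM acetals and the aryl ketone are untouched), unveiling exactly the phenol that will become the ring oxygen.

Step 5
Reactants: 6 1-[2-hydroxy-4-methoxy-3,6-bis(methoxymethoxy)phenyl]ethanone; 7 4-(benzyloxy)benzaldehyde (commercial)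
Product: 9 (E)-3-[4-(benzyloxy)phenyl]-1-[2-hydroxy-4-methoxy-3,6-bis(methoxymethoxy)phenyl]prop-2-en-1-one, via aldol adduct 8 (not isolated)
Conditions: 7 (1.2 equiv), 50% aq KOH, EtOH, rt, 36 h; AcOH to pH 6
Reagents that add atoms: none
Why: Claisen–Schmidt crossed aldol condensation of a methyl ketone enolate with a non-enolisable aldehyde; E1cB dehydration of 8 removes its carbinol centre and gives the thermodynamically favoured E-enone.

Step 6
Reactants: 9 (E)-3-[4-(benzyloxy)phenyl]-1-[2-hydroxy-4-methoxy-3,6-bis(methoxymethoxy)phenyl]prop-2-en-1-one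
Product: 11 2-[4-(benzyloxy)phenyl]-3-hydroxy-7-methoxy-5,8-bis(methoxymethoxy)-4H-chromen-4-one, via trans-dihydroflavonol 10 (not isolated)
Conditions: 30% H2O2 (5 equiv), 2 M aq NaOH (5 equiv), MeOH/THF, 0 °C → rt, 6 h; AcOH
Reagents that add atoms: hydrogen peroxide, OO
Why: Algar–Flynn–Oyamada reaction; oxidative oxa-Michael ring closure of the 2'-phenoxide gives racemic trans-dihydroflavonol 10, which alkaline H2O2 dehydrogenates to the flavonol, erasing both transient stereocentres.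

Step 7
Reactants: 11 2-[4-(benzyloxy)phenyl]-3-hydroxy-7-methoxy-5,8-bis(methoxymethoxy)-4H-chromen-4-one
Product: 12 3-(benzyloxy)-2-[4-(benzyloxy)phenyl]-7-methoxy-5,8-bis(methoxymethoxy)-4H-chromen-4-one
Conditions: BnBr (1.3 equiv), K2CO3 (2 equiv), DMF, rt → 40 °C
Reagents that add atoms: benzyl bromide, BrCc1ccccc1
Why: Williamson ether synthesis on the acidic enolic 3-OH, the only free hydroxyl in 11.

Step 8
Reactants: 12 3-(benzyloxy)-2-[4-(benzyloxy)phenyl]-7-methoxy-5,8-bis(methoxymethoxy)-4H-chromen-4-one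
Product: 13 3-(benzyloxy)-2-[4-(benzyloxy)phenyl]-5,8-dihydroxy-7-methoxy-4H-chromen-4-one
Conditions: 3 M HCl in MeOH/THF, 50 °C, 2 h, Ar
Reagents that add atoms: none
Why: Acid-catalysed acetal exchange with methanol removes both MOM groups while the benzyl ethers and the methyl ether are stable to dilute protic acid.

Step 9
Reactants: 13 3-(benzyloxy)-2-[4-(benzyloxy)phenyl]-5,8-dihydroxy-7-methoxy-4H-chromen-4-one
Product: 14 3-(benzyloxy)-2-[4-(benzyloxy)phenyl]-5-hydroxy-7-methoxy-4-oxo-4H-chromen-8-yl acetate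
Conditions: Ac2O (1.05 equiv), pyridine, CH2Cl2, 0 °C, Ar
Reagents that add atoms: acetic anhydride, CC(=O)OC(C)=O
Why: Chemoselective O-acylation; the 5-OH is locked in a strong hydrogen bond to the C-4 carbonyl and is not acetylated under these mild conditions, so only the free 8-OH reacts.

Step 10
Reactants: 14 3-(benzyloxy)-2-[4-(benzyloxy)phenyl]-5-hydroxy-7-methoxy-4-oxo-4H-chromen-8-yl acetate
Product: 15 3,5-dihydroxy-2-(4-hydroxyphenyl)-7-methoxy-4-oxo-4H-chromen-8-yl acetate (pollenitin 8-acetate)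
Conditions: H2 (1 atm), 10% Pd/C, EtOAc/THF, rt
Reagents that add atoms: none
Why: Neutral catalytic hydrogenolysis removes both benzyl ethers without touching the aryl acetate, and the acetate has no neighbouring free OH to migrate to.

**Compound list**

1 | 1-(2,6-dihydroxy-4-methoxyphenyl)ethanone | CC(=O)c1c(O)cc(OC)cc1O | starting material
2 | 1-[2-(benzyloxy)-6-hydroxy-4-methoxyphenyl]ethanone | CC(=O)c1c(O)cc(OC)cc1OCc2ccccc2 | intermediate
3 | potassium 3-acetyl-2-(benzyloxy)-4-hydroxy-6-methoxyphenyl sulfate (not isolated) | CC(=O)c1c(O)cc(OC)c(OS(=O)(=O)[O-])c1OCc2ccccc2.[K+] | intermediate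
4 | 1-[2-(benzyloxy)-3,6-dihydroxy-4-methoxyphenyl]ethanone | CC(=O)c1c(O)cc(OC)c(O)c1OCc2ccccc2 | intermediate
5 | 1-[2-(benzyloxy)-4-methoxy-3,6-bis(methoxymethoxy)phenyl]ethanone | CC(=O)c1c(OCOC)cc(OC)c(OCOC)c1OCc2ccccc2 | intermediate
6 | 1-[2-hydroxy-4-methoxy-3,6-bis(methoxymethoxy)phenyl]ethanone | CC(=O)c1c(OCOC)cc(OC)c(OCOC)c1O | intermediate
7 | 4-(benzyloxy)benzaldehyde | O=Cc1ccc(OCc2ccccc2)cc1 | starting material
8 | rac-3-[4-(benzyloxy)phenyl]-3-hydroxy-1-[2-hydroxy-4-methoxy-3,6-bis(methoxymethoxy)phenyl]propan-1-one (not isolated; racemic, one enantiomer drawn) | COCOc1cc(OC)c(OCOC)c(O)c1C(=O)C[C@@H](O)c2ccc(OCc3ccccc3)cc2 | intermediate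
9 | (E)-3-[4-(benzyloxy)phenyl]-1-[2-hydroxy-4-methoxy-3,6-bis(methoxymethoxy)phenyl]prop-2-en-1-one | COCOc1cc(OC)c(OCOC)c(O)c1C(=O)/C=C/c2ccc(OCc3ccccc3)cc2 | intermediate
10 | rac-(2R,3R)-2-[4-(benzyloxy)phenyl]-3-hydroxy-7-methoxy-5,8-bis(methoxymethoxy)chroman-4-one (not isolated; trans, racemic, 2R,3R drawn) | O=C1c2c(OCOC)cc(OC)c(OCOC)c2O[C@H](c3ccc(OCc4ccccc4)cc3)[C@H]1O | intermediate
11 | 2-[4-(benzyloxy)phenyl]-3-hydroxy-7-methoxy-5,8-bis(methoxymethoxy)-4H-chromen-4-one | COCOc1cc(OC)c(OCOC)c2oc(-c3ccc(OCc4ccccc4)cc3)c(O)c(=O)c12 | intermediate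
12 | 3-(benzyloxy)-2-[4-(benzyloxy)phenyl]-7-methoxy-5,8-bis(methoxymethoxy)-4H-chromen-4-one | COCOc1cc(OC)c(OCOC)c2oc(-c3ccc(OCc4ccccc4)cc3)c(OCc5ccccc5)c(=O)c12 | intermediate
13 | 3-(benzyloxy)-2-[4-(benzyloxy)phenyl]-5,8-dihydroxy-7-methoxy-4H-chromen-4-one | COc1cc(O)c2c(=O)c(OCc3ccccc3)c(-c4ccc(OCc5ccccc5)cc4)oc2c1O | intermediate
14 | 3-(benzyloxy)-2-[4-(benzyloxy)phenyl]-5-hydroxy-7-methoxy-4-oxo-4H-chromen-8-yl acetate | COc1cc(O)c2c(=O)c(OCc3ccccc3)c(-c4ccc(OCc5ccccc5)cc4)oc2c1OC(C)=O | intermediate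
15 | 3,5-dihydroxy-2-(4-hydroxyphenyl)-7-methoxy-4-oxo-4H-chromen-8-yl acetate (pollenitin 8-acetate) | COc1cc(O)c2c(=O)c(O)c(-c3ccc(O)cc3)oc2c1OC(C)=O | target

**Totals**

Total step count: 10. Longest linear sequence: 10 steps (1 → 15); aldehyde 7 is purchased.

**Three steps most likely to fail**

Risk 1, step 2 (Elbs oxidation). Conversions are typically modest, with much recovered 2 and some over-oxidation. Fallback: set out from 2 and oxidise it with ON(SO3K)2 (potassium nitrosodisulfonate; KH2PO4 buffer, water/acetone, rt; Teuber oxidation) to the para-quinone 2-acetyl-3-(benzyloxy)-5-methoxycyclohexa-2,5-diene-1,4-dione F1. Reduction of the quinone with Na2S2O4 in EtOAc/water gives the hydroquinone and comes back to the route at 4.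

Risk 2, step 6 (Algar–Flynn–Oyamada). The 6'-alkoxy group of 9 can divert the reaction towards an aurone. Fallback: set out from 9 and cyclise it with NaOAc in refluxing EtOH to the racemic flavanone 2-[4-(benzyloxy)phenyl]-7-methoxy-5,8-bis(methoxymethoxy)chroman-4-one F2. Dehydrogenate this with DDQ in refluxing dioxane to the flavone 2-[4-(benzyloxy)phenyl]-7-methoxy-5,8-bis(methoxymethoxy)-4H-chromen-4-one F3. Epoxidise the flavone with dimethyldioxirane (acetone/CH2Cl2, 0 °C) to the racemic cis-fused epoxide 1a-[4-(benzyloxy)phenyl]-4-methoxy-3,6-bis(methoxymethoxy)-1a,7a-dihydro-7H-oxireno[2,3-b]chromen-7-one F4. Isomerisation of the epoxide on silica gel or with a trace of p-TsOH gives the 3-hydroxyflavone and comes back to the route at 11.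

Risk 3, step 9 (selective 8-O-acetylation of the air-sensitive hydroquinone 13). Some 5,8-diacetate or the 5,8-quinone may form. Fallback: set out from 12 and remove only the much more labile peri 5-O-MOM group (catalytic HCl, MeOH/CH2Cl2, 0 °C) to give 3-(benzyloxy)-2-[4-(benzyloxy)phenyl]-5-hydroxy-7-methoxy-8-(methoxymethoxy)-4H-chromen-4-one F5. Benzylate its chelated 5-OH under forcing conditions (BnBr, K2CO3, DMF, 70 °C) to 3,5-bis(benzyloxy)-2-[4-(benzyloxy)phenyl]-7-methoxy-8-(methoxymethoxy)-4H-chromen-4-one F6. Cleave the remaining MOM group (3 M HCl, MeOH/THF, 50 °C) to 3,5-bis(benzyloxy)-2-[4-(benzyloxy)phenyl]-8-hydroxy-7-methoxy-4H-chromen-4-one F7, whose only free hydroxyl is the 8-OH. Acetylate it (Ac2O, pyridine) to 3,5-bis(benzyloxy)-2-[4-(benzyloxy)phenyl]-7-methoxy-4-oxo-4H-chromen-8-yl acetate F8. Hydrogenolysis (H2, 10% Pd/C, EtOAc/THF) removes all three benzyl ethers and comes back to the route at 15.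

**Further compounds**

F1 | step 2 | 2-acetyl-3-(benzyloxy)-5-methoxycyclohexa-2,5-diene-1,4-dione | CC(=O)C1=C(OCc2ccccc2)C(=O)C(OC)=CC1=O
F2 | step 6 | rac-2-[4-(benzyloxy)phenyl]-7-methoxy-5,8-bis(methoxymethoxy)chroman-4-one (racemic, one enantiomer drawn) | O=C1C[C@@H](c2ccc(OCc3ccccc3)cc2)Oc2c(OCOC)c(OC)cc(OCOC)c12
F3 | step 6 | 2-[4-(benzyloxy)phenyl]-7-methoxy-5,8-bis(methoxymethoxy)-4H-chromen-4-one | COCOc1cc(OC)c(OCOC)c2oc(-c3ccc(OCc4ccccc4)cc3)cc(=O)c12
F4 | step 6 | rac-1a-[4-(benzyloxy)phenyl]-4-methoxy-3,6-bis(methoxymethoxy)-1a,7a-dihydro-7H-oxireno[2,3-b]chromen-7-one (cis-fused, racemic, one enantiomer drawn) | O=C1c2c(OCOC)cc(OC)c(OCOC)c2O[C@]2(c3ccc(OCc4ccccc4)cc3)O[C@H]12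
F5 | step 9 | 3-(benzyloxy)-2-[4-(benzyloxy)phenyl]-5-hydroxy-7-methoxy-8-(methoxymethoxy)-4H-chromen-4-one | COCOc1c(OC)cc(O)c2c(=O)c(OCc3ccccc3)c(-c4ccc(OCc5ccccc5)cc4)oc12
F6 | step 9 | 3,5-bis(benzyloxy)-2-[4-(benzyloxy)phenyl]-7-methoxy-8-(methoxymethoxy)-4H-chromen-4-one | COCOc1c(OC)cc(OCc6ccccc6)c2c(=O)c(OCc3ccccc3)c(-c4ccc(OCc5ccccc5)cc4)oc12
F7 | step 9 | 3,5-bis(benzyloxy)-2-[4-(benzyloxy)phenyl]-8-hydroxy-7-methoxy-4H-chromen-4-one | COc1cc(OCc6ccccc6)c2c(=O)c(OCc3ccccc3)c(-c4ccc(OCc5ccccc5)cc4)oc2c1O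
F8 | step 9 | 3,5-bis(benzyloxy)-2-[4-(benzyloxy)phenyl]-7-methoxy-4-oxo-4H-chromen-8-yl acetate | COc1cc(OCc6ccccc6)c2c(=O)c(OCc3ccccc3)c(-c4ccc(OCc5ccccc5)cc4)oc2c1OC(C)=O
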